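**Overview**

- Retrosynthesis: a benzyl carbonate is first removed from the phenol oxygen. The saturated acyl chain is then cut at the C8–C9 CH2–CH2 bond (C1 is the ester carbonyl). Last come the alkyl ester C–O bond and a tert-butyl ester that tells the two ends of a C9 diacid apart.
- Enabling feature: C2–C25 of the pentacosanoyl chain is an unbranched, unfunctionalised run of CH2 groups ending in CH3. C1–C8 can therefore come from a C9 diacid and C9–C25 from a C18 fatty acid, each after loss of one CO2. The only ring, the para-disubstituted benzene, is bought and never made.
- Forward: azelaic acid 1 is converted into its mono-tert-butyl ester 2, which is esterified with the primary hydroxyl of tyrosol 3 to give 4. The phenol is capped (5), the tert-butyl ester is cleaved (acid 6), and anodic decarboxylative coupling with stearic acid 7 joins C8 to C9 (8). Hydrogenolysis then frees the phenol of the target 9.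
- No ring is formed. The target has no stereocentre and no C=C bond, so no stereochemistry has to be set.

Key step: step 5

Remark: the acyl chain is numbered from the ester carbonyl (C1) to the terminal methyl (C25). Short-lived species (anodic alkyl radicals, phosphonium intermediates) are not counted as compounds.

**Route**

Step 1
Reactants: 1 azelaic acid (nonanedioic acid)
Product: 2 mono-tert-butyl azelate (9-tert-butoxy-9-oxononanoic acid)
Conditions: Me2NCH(Ot-Bu)2 (1.1 equiv, slow addition), toluene, 85 °C
Reagents that add atoms: N,N-dimethylformamide di-tert-butyl acetal, CN(C)C(OC(C)(C)C)OC(C)(C)C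
Why: Amide acetal esterification, in which the acid protonates the acetal and the carboxylate is tert-butylated by the resulting alkoxy-iminium ion; with about one equivalent a near-statistical mixture is expected, from which the diacid crystallises on cooling for re-use, the neutral diester stays in the organic phase on bicarbonate extraction, and the half-ester is obtained on acidification.

Step 2
Reactants: 2 mono-tert-butyl azelate (1.1 equiv); 3 tyrosol, 2-(4-hydroxyphenyl)ethanol
Product: 4 tert-butyl 2-(4-hydroxyphenyl)ethyl nonanedioate
Conditions: PPh3, DIAD (added last, dropwise), THF, 0 °C to rt
Reagents that add atoms: none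
Why: Mitsunobu esterification, in which the carboxylic acid (pKa about 5) protonates the phosphine–azodicarboxylate betaine far more readily than the phenol (pKa about 10), so the carboxylate and not the phenoxide displaces the oxyphosphonium group of the primary alcohol in an SN2 step and the phenol should stay free.

Step 3
Reactants: 4 tert-butyl 2-(4-hydroxyphenyl)ethyl nonanedioate
Product: 5 tert-butyl 2-[4-(benzyloxycarbonyloxy)phenyl]ethyl nonanedioate
Conditions: CbzCl, Et3N, CH2Cl2, 0 °C
Reagents that add atoms: benzyl chloroformate, O=C(Cl)OCc1ccccc1
Why: Carbonate formation by acylation of the phenol with a chloroformate under amine base; the phenol is the only nucleophile left in the molecule and both esters are inert at this temperature.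

Step 4
Reactants: 5 tert-butyl 2-[4-(benzyloxycarbonyloxy)phenyl]ethyl nonanedioate
Product: 6 9-{2-[4-(benzyloxycarbonyloxy)phenyl]ethoxy}-9-oxononanoic acid
Conditions: TFA, CH2Cl2 (1:3), 0 °C to rt; toluene co-evaporation
Reagents that add atoms: none
Why: Acidolysis of a tert-butyl ester through the tert-butyl cation, which is lost as isobutene; the primary alkyl ester and the aryl benzyl carbonate cannot ionise in this way and should survive trifluoroacetic acid at room temperature.

Step 5
Reactants: 6 9-{2-[4-(benzyloxycarbonyloxy)phenyl]ethoxy}-9-oxononanoic acid; 7 stearic acid (octadecanoic acid, 4 equiv, part of it fed during the run)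
Product: 8 2-[4-(benzyloxycarbonyloxy)phenyl]ethyl pentacosanoate
Conditions: undivided cell, smooth Pt foil anode, Pt cathode, constant current ca. 0.25 A cm−2, KOH (5 mol% of total acid, premixed with 7), MeOH–hexane (3:1), 40–45 °C, ca. 1.1 F per mol of acid, stopped while the bath is still acidic
Reagents that add atoms: none
Why: Both carboxylates are discharged at the platinum anode and lose CO2, giving the 7-(alkoxycarbonyl)heptyl radical from 6 (C1–C8) and the heptadecyl radical from 7 (C9–C25) in high concentration at the electrode surface, where they combine to form the C8–C9 sp3–sp3 bond while protons are reduced to H2 at the cathode. The closest known reaction type is the mixed Kolbe electrolysis of a fatty acid with a dicarboxylic acid half-ester, a standard route to long-chain esters, applied here to a half-ester whose alcohol part is a protected tyrosol instead of methanol. No ring is closed and no stereocentre is created. The step needs heterocoupling over homocoupling and the radical pathway over the carbocation (Hofer–Moest) pathway: the fourfold excess of cheap stearic acid should, on statistics, send most of the radicals from 6 into the cross product, and two unbranched acids without α-substituents on smooth platinum at high current density in weakly acidic methanol favour radical dimerisation. The arene is kept from the anode by its electron-poor carbonate cap and its distance of seven CH2 groups plus the ester from the radical centre, while premixing the base with 7, partial neutralisation only and stopping short of the alkaline end point protect the aryl carbonate and the tyrosol ester from methoxide. The coupling products carry no, one or two aryl carbonate groups (tetratriacontane, 8, and the symmetrical C16 diester), so they should separate cleanly on silica, with residual acids retained and unreacted 6 recoverable.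

Step 6
Reactants: 8 2-[4-(benzyloxycarbonyloxy)phenyl]ethyl pentacosanoate
Product: 9 2-(4-hydroxyphenyl)ethyl pentacosanoate (target)
Conditions: H2 (1 atm), 10% Pd/C, EtOAc–THF, 35–40 °C
Reagents that add atoms: none
Why: Hydrogenolysis of the benzylic C–O bond on palladium gives toluene and an aryl carbonic acid that loses CO2 to the free phenol; the alkyl ester, the saturated chain and the benzene ring are inert under these neutral conditions.

**Compound list**

1 | azelaic acid (nonanedioic acid) | OC(=O)CCCCCCCC(=O)O | starting material
2 | mono-tert-butyl azelate (9-tert-butoxy-9-oxononanoic acid) | CC(C)(C)OC(=O)CCCCCCCC(=O)O | intermediate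
3 | tyrosol, 2-(4-hydroxyphenyl)ethanol | OCCc1ccc(O)cc1 | starting material
4 | tert-butyl 2-(4-hydroxyphenyl)ethyl nonanedioate | CC(C)(C)OC(=O)CCCCCCCC(=O)OCCc1ccc(O)cc1 | intermediate
5 | tert-butyl 2-[4-(benzyloxycarbonyloxy)phenyl]ethyl nonanedioate | CC(C)(C)OC(=O)CCCCCCCC(=O)OCCc1ccc(OC(=O)OCc2ccccc2)cc1 | intermediate
6 | 9-{2-[4-(benzyloxycarbonyloxy)phenyl]ethoxy}-9-oxononanoic acid | OC(=O)CCCCCCCC(=O)OCCc1ccc(OC(=O)OCc2ccccc2)cc1 | intermediate
7 | stearic acid (octadecanoic acid) | CCCCCCCCCCCCCCCCCC(=O)O | starting material
8 | 2-[4-(benzyloxycarbonyloxy)phenyl]ethyl pentacosanoate | CCCCCCCCCCCCCCCCCCCCCCCCC(=O)OCCc1ccc(OC(=O)OCc2ccccc2)cc1 | intermediate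
9 | 2-(4-hydroxyphenyl)ethyl pentacosanoate | CCCCCCCCCCCCCCCCCCCCCCCCC(=O)OCCc1ccc(O)cc1 | target

**Count**

Total step count: 6. Longest linear sequence: 6 steps (1 → 2 → 4 → 5 → 6 → 8 → 9); tyrosol 3 and stearic acid 7 are bought.

**Steps most likely to fail**

Step 5 (key step). Two processes may go wrong. The aryl carbonate may be methanolysed in the basic layer at the cathode, after which the freed phenol is oxidised at the anode and films the platinum surface, diverting current from radical coupling. In addition, the statistical nature of the coupling may leave too little cross product beside the two symmetrical dimers. The fallback sets out from acid 6 and comes back at 8, making the same C8–C9 bond by a nickel-catalysed decarboxylative alkyl–alkyl Negishi coupling. Acid 6 is condensed with N-hydroxyphthalimide (N,N'-diisopropylcarbodiimide, CH2Cl2, rt) to the redox-active ester 1,3-dioxoisoindolin-2-yl 2-[4-(benzyloxycarbonyloxy)phenyl]ethyl nonanedioate F1. Commercial 1-bromoheptadecane is converted with Mg turnings in THF into heptadecylmagnesium bromide F2, and this with ZnCl2 (0.5 equiv) into diheptadecylzinc F3. F1 and F3 are then coupled with NiCl2·MeOCH2CH2OMe and 4,4'-di-tert-butyl-2,2'-bipyridine in THF/DMF at room temperature, which should give 8 without a statistical partner. Dialkylzinc reagents are not expected to attack the carbonate or the ester at this temperature.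

Step 2. The phenol oxygen may be alkylated by the activated primary alcohol (ether formation, oligomers) wherever the local supply of carboxylic acid runs low, and the product may be hard to free from triphenylphosphine oxide. The fallback sets out from tyrosol 3 and comes back at 5, bypassing 4, by masking the phenol first. Treatment of 3 with benzyl chloroformate and K2CO3 in acetone at 0 °C acylates only the phenoxide and should give benzyl 4-(2-hydroxyethyl)phenyl carbonate F4. Its single remaining hydroxyl is then esterified with acid 2 by carbodiimide coupling (EDC hydrochloride, catalytic DMAP, CH2Cl2, 0 °C), which gives 5 directly.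

Step 1. Over-esterification to the di-tert-butyl ester and losses in separating diacid, half-ester and diester may make the half-ester hard to obtain pure. The fallback sets out from 1 and comes back at 2 by differentiating the two ends stepwise.
- Fischer esterification (MeOH, catalytic H2SO4, reflux) gives dimethyl nonanedioate F5.
- Half-saponification with Ba(OH)2 (0.5 equiv) in methanol follows. The barium salt of the half-ester precipitates and is thereby withdrawn from the second hydrolysis; HCl then gives 9-methoxy-9-oxononanoic acid F6.
- The free acid is tert-butylated with isobutene and catalytic H2SO4 in CH2Cl2 in a sealed vessel to tert-butyl methyl nonanedioate F7.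
- LiOH (1 equiv) in THF/H2O at 0 °C cleaves only the methyl ester, and acidification with cold dilute HCl gives 2.

**Further compounds**

F1 | step 5 | 1,3-dioxoisoindolin-2-yl 2-[4-(benzyloxycarbonyloxy)phenyl]ethyl nonanedioate | O=C(CCCCCCCC(=O)OCCc1ccc(OC(=O)OCc2ccccc2)cc1)ON1C(=O)c2ccccc2C1=O
F2 | step 5 | heptadecylmagnesium bromide | CCCCCCCCCCCCCCCCC[Mg]Br
F3 | step 5 | diheptadecylzinc | CCCCCCCCCCCCCCCCC[Zn]CCCCCCCCCCCCCCCCC
F4 | step 2 | benzyl 4-(2-hydroxyethyl)phenyl carbonate | OCCc1ccc(OC(=O)OCc2ccccc2)cc1
F5 | step 1 | dimethyl nonanedioate | COC(=O)CCCCCCCC(=O)OC
F6 | step 1 | 9-methoxy-9-oxononanoic acid | COC(=O)CCCCCCCC(=O)O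
F7 | step 1 | tert-butyl methyl nonanedioate | COC(=O)CCCCCCCC(=O)OC(C)(C)C
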